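(The constants stand for no real mixture.)

A charge of free catalyst far smaller than the substrate must go round its loop many times, so count the turns.

- blue: substrate 10 mM; coupling partner 12.0 mM; free catalyst 75 µM; time 2.0 min
- amber: substrate 10 mM; coupling partner 12.0 mM; free catalyst 190 µM; time 2.0 min

    catalyst intermediate C ⇌ by-product + catalyst intermediate D (K1 = 0.0058 M, k1 = 2.67 s⁻¹)
    coupling partner + catalyst intermediate B ⇌ catalyst intermediate C (K2 = 30 M⁻¹, k2 = 264 M⁻¹ s⁻¹)
    catalyst intermediate A → catalyst intermediate B (k3 = 3.78 s⁻¹)
    catalyst intermediate D → free catalyst + target (k4 = 2.83 s⁻¹)
    substrate + free catalyst → catalyst intermediate A (k5 = 56.2 M⁻¹ s⁻¹)

- which of these there is most of at the end, counted by the substrate in it, blue (substrate / target / catalyst intermediate C / catalyst intermediate B)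
- which of these there is most of at the end, counted by the substrate in it, amber (substrate / target / catalyst intermediate C / catalyst intermediate B)
- the largest of these amounts at the end, in percent of the substrate charged, blue
- the largest of these amounts at the end, in percent of the substrate charged, amber

How many turns does the substrate need? The turnover number for full conversion, substrate charge over catalyst charge, is 133 in blue and 52.6 in amber.

How long is one turn? Take the turn time: the seconds a catalyst spends in all its forms per finished turn. At the start, free catalyst waits 1.78 s for substrate. Catalyst intermediate C falls back to catalyst intermediate B 3.30 times per forward passage, so catalyst intermediate B holds the catalyst for 1.36 s. With the short stays in the other forms, the turn time is 4.13 s. That pace allows 29.1 turns, a little more than the 26.3 amber needs for half its substrate, so the pace must be checked.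

Does the pace hold? At a conversion of 0.5, substrate and coupling partner are down, and by-product pushes catalyst intermediate D back, stretching the return traffic by a factor of 1.81. The turn time there is 8.63 s, longer than at the start.

Does amber reach that conversion? At the mean of the two turn times it needs 2.80 min, longer than the 2.0 min allowed, so by this reckoning substrate stays ahead of target in amber, and in blue with its larger turnover number too. Let the turn time climb in a straight line and add it up over the conversion. I then get finished turns worth 18.2 % of the charge in blue and 38.8 % in amber.

The forecast says substrate at 80 % in blue and substrate at 58 % in amber: “unreacted substrate remains the largest pool in both runs”.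

The simulation gives substrate at 80.6 % in blue, with target 19.0 %, and substrate at 58.2 % in amber, with target 40.7 %.

Amber stands below blue because of its larger catalyst charge: take that difference away, running amber with blue's catalyst charge, and its substrate goes from 58.2 % to 80.6 %. Amber's simulated target gives a mean turn time of 5.61 s, above the starting 4.13 s and below 8.63 s. The same climbing turn time, applied to blue with 0.30 mM of free catalyst, reckons 54.6 %, and that flask stands at target 55.8 %, more than its substrate at 42.4 %.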